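Assumption: germacrane numbering is used (C1 ketone, C2 =CH, C3 enol-ether carbon, C4 CHMe, C5, C6 lactone carbinol, C7, C8 ester carbinol, C9, C10 quaternary C–O, C11 CHMe, C12 lactone C=O); in step 3 the BINAP antipode is the one that delivers the (S)-lactone (checked by optical rotation, otherwise the antipode is used).

**Retrosynthetic overview**
1. The tiglate goes on last; the γ-lactone and the 10-membered carbocycle (a 9-membered oxa-bridged ring) are closed together by a SmI2 ketyl–enoate cyclisation that joins C6 (aldehyde carbon used as a ketyl nucleophile) to C7 (β-carbon of the enoate).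
2. The seco-aldehyde comes from a 2,2,5-trisubstituted 3(2H)-furanone: the C10 vinyl group is hydroformylated, then D-proline α-aminoxylation/Wittig sets C8 and builds the (E)-enoate.
3. The furanone (first ring) comes from a γ-hydroxy ynone, made from the lithium acetylide of (R)-3-methylpent-1-en-4-yn-3-ol and (S)-α-methyl-γ-butyrolactone.
4. Stereocentres: C10 by Sharpless epoxidation, C4 by Ru–BINAP hydrogenation, C8 by D-proline, and C6, C7, C11 by substrate control in the key step.
5. Ring order: furanone, then carbocycle and lactone in one step; no protecting groups.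

**Route**

Step 1
Reactants: 1 (E)-3-methylpent-2-en-4-yn-1-ol
Product: 2 [(2S,3S)-3-ethynyl-3-methyloxiran-2-yl]methanol
Conditions: Ti(OiPr)4 (5 mol %), L-(+)-diisopropyl tartrate (7 mol %), t-BuOOH, molecular sieves (4 Å), CH2Cl2, −20 °C
Reagents that add atoms: tert-butyl hydroperoxide, CC(C)(C)OO
Why: Katsuki–Sharpless asymmetric epoxidation of an (E)-trisubstituted allylic alcohol; the L-(+)-tartrate delivers oxygen to the same face as in geraniol (which gives the 2S,3S epoxide), fixing the tertiary C–O centre that becomes C10.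

Step 2
Reactants: 2 [(2S,3S)-3-ethynyl-3-methyloxiran-2-yl]methanol
Product: 4 (R)-3-methylpent-1-en-4-yn-3-ol, via epoxy iodide 3 (not isolated)
Conditions: PPh3, I2, imidazole, CH2Cl2, 0 °C; then Zn dust, AcOH, EtOH, 0 °C to rt
Reagents that add atoms: none
Why: Appel-type iodination followed by zinc-induced reductive β-elimination opens the epoxide to the transposed tertiary vinyl carbinol (the route used for linalool from epoxygeraniol); the quaternary C–O bond is never broken, so the configuration is retained.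

Step 3
Reactants: 5 α-methylene-γ-butyrolactone
Product: 6 (S)-3-methyldihydrofuran-2(3H)-one
Conditions: H2 (50 atm), Ru(OAc)2[(R)-BINAP] (0.5 mol %), CH2Cl2, 50 °C
Reagents that add atoms: none
Why: Noyori-type Ru–BINAP asymmetric hydrogenation of the exocyclic enoate; ligand-controlled face selection sets the methyl-bearing centre that becomes C4 (S).

Step 4
Reactants: 4 (R)-3-methylpent-1-en-4-yn-3-ol; 6 (S)-3-methyldihydrofuran-2(3H)-one
Product: 7 (3R,7S)-3,9-dihydroxy-3,7-dimethylnon-1-en-4-yn-6-one
Conditions: 4, n-BuLi (2.05 equiv), THF, −78 to 0 °C; then 6, −78 to −40 °C; aq. NH4Cl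
Reagents that add atoms: none
Why: Acyl substitution of the lactone by the acetylide of the alkoxide–acetylide dianion; the lactol alkoxide resists a second addition and opens on work-up to the hydroxy ynone; no stereocentre is formed and the low temperature protects the α-methyl centre.

Step 5
Reactants: 7 (3R,7S)-3,9-dihydroxy-3,7-dimethylnon-1-en-4-yn-6-one
Product: 9 (2R)-2-ethenyl-5-[(2S)-4-hydroxybutan-2-yl]-2-methylfuran-3(2H)-one, via enaminone 8 (not isolated)
Conditions: Et2NH (2 equiv), EtOH, rt; then AcOH–H2O (3:1), 40 °C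
Reagents that add atoms: none
Why: Jackson–Raphael 3(2H)-furanone synthesis: conjugate addition of the amine to the ynone, hydrolysis to the α'-hydroxy-1,3-diketone and cyclodehydration by the tertiary hydroxyl give the endocyclic vinylogous ester (a net isomerisation); no stereocentre is formed or broken.

Step 6
Reactants: 9 (2R)-2-ethenyl-5-[(2S)-4-hydroxybutan-2-yl]-2-methylfuran-3(2H)-one
Product: 10 3-{(2R)-5-[(2S)-4-hydroxybutan-2-yl]-2-methyl-3-oxo-2,3-dihydrofuran-2-yl}propanal
Conditions: CO/H2 (1:1, 10 bar), Rh(acac)(CO)2 (1 mol %), Xantphos (2 mol %), toluene, 70 °C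
Reagents that add atoms: carbon monoxide, [C-]#[O+]
Why: Rhodium-catalysed hydroformylation; the quaternary allylic carbon (neohexene-type alkene) and the wide-bite-angle ligand enforce the linear aldehyde, which supplies C7; the alkene cannot isomerise.

Step 7
Reactants: 10 3-{(2R)-5-[(2S)-4-hydroxybutan-2-yl]-2-methyl-3-oxo-2,3-dihydrofuran-2-yl}propanal; 11 ethyl 2-(triphenylphosphoranylidene)propanoate
Product: 13 ethyl (2E,4S)-4-(anilinooxy)-5-{(2R)-5-[(2S)-4-hydroxybutan-2-yl]-2-methyl-3-oxo-2,3-dihydrofuran-2-yl}-2-methylpent-2-enoate, via aminooxy aldehyde 12 (not isolated)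
Conditions: PhNO (1.0 equiv), D-proline (20 mol %), DMSO, 20 °C; then 11 (1.5 equiv), CH2Cl2, 0 °C to rt
Reagents that add atoms: nitrosobenzene, O=Nc1ccccc1; 11 ethyl 2-(triphenylphosphoranylidene)propanoate, CCOC(=O)C(C)=P(c1ccccc1)(c1ccccc1)c1ccccc1
Why: Proline-catalysed α-aminoxylation (enamine catalysis, O-selective nitroso aldol) sets C8 under catalyst control (L-proline gives R, so D-proline gives the required S), and the in-situ Wittig reaction of the stabilised ylide gives the (E)-trisubstituted enoate.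

Step 8
Reactants: 13 ethyl (2E,4S)-4-(anilinooxy)-5-{(2R)-5-[(2S)-4-hydroxybutan-2-yl]-2-methyl-3-oxo-2,3-dihydrofuran-2-yl}-2-methylpent-2-enoate
Product: 14 ethyl (2E,4S)-4-hydroxy-5-{(2R)-5-[(2S)-4-hydroxybutan-2-yl]-2-methyl-3-oxo-2,3-dihydrofuran-2-yl}-2-methylpent-2-enoate
Conditions: Cu(OAc)2 (30 mol %), EtOH, rt
Reagents that add atoms: none
Why: Copper-catalysed N–O cleavage of the anilinooxy group, the standard sequel to aminoxylation; the C8–O bond is untouched, so the configuration is retained.

Step 9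
Reactants: 14 ethyl (2E,4S)-4-hydroxy-5-{(2R)-5-[(2S)-4-hydroxybutan-2-yl]-2-methyl-3-oxo-2,3-dihydrofuran-2-yl}-2-methylpent-2-enoate
Product: 15 ethyl (2E,4S)-4-hydroxy-2-methyl-5-{(2R)-2-methyl-3-oxo-5-[(2S)-4-oxobutan-2-yl]-2,3-dihydrofuran-2-yl}pent-2-enoate
Conditions: TEMPO (10 mol %), PhI(OAc)2 (1.1 equiv), CH2Cl2, rt
Reagents that add atoms: none
Why: Oxoammonium (TEMPO/PhI(OAc)2) oxidation is selective for the primary alcohol over the secondary, electron-poor allylic C8 alcohol and gives the C6 aldehyde without touching C4.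

Step 10
Reactants: 15 ethyl (2E,4S)-4-hydroxy-2-methyl-5-{(2R)-2-methyl-3-oxo-5-[(2S)-4-oxobutan-2-yl]-2,3-dihydrofuran-2-yl}pent-2-enoate
Product: 17 (4S,6R,7R,8S,10R,11S)-8-hydroxy-1-oxo-3,10-epoxygermacr-2-en-6,12-olide (the target lacking the tigloyl group), via macrocyclic hydroxy ester 16 (not isolated)
Conditions: SmI2 (2.5 equiv, 0.1 M in THF) added over 4 h to 15 (2 mM) and t-BuOH (3 equiv) in THF, 0 °C to rt; aq. potassium sodium tartrate
Reagents that add atoms: none
Why: Proposed new method: SmI2 reduces only the aldehyde (vinylogous esters and enoates are not reduced without HMPA) to a samarium ketyl, a reversed-polarity C6 nucleophile that adds to C7, the β-carbon of the enoate; a second electron gives the ester enolate, which is protonated, and the trivalent samarium C6 alkoxide lactonises; the closest known reaction types are the Fukuzawa SmI2 ketyl–acrylate γ-lactone synthesis and SmI2 ketyl–olefin closures of 8-membered rings, here extended to a 9-membered oxa-bridged ring; the ketyl has no 5-exo path to the furanone; C7 is set because A(1,3) strain holds C8–H in the alkene plane so the tether (C9 side) attacks anti to O8, C6 by the staggered chelated transition state with H6 inside and the O–Sm group anti to C8 (trans lactone), and C11 by protonation anti to the pseudo-axial C7–H, as in hydride reductions of α-methylene germacranolides, which is also the thermodynamic epimer.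

Step 11
Reactants: 17 (4S,6R,7R,8S,10R,11S)-8-hydroxy-1-oxo-3,10-epoxygermacr-2-en-6,12-olide; 18 tigloyl chloride
Product: 19 CNP0235937.1 (target)
Conditions: 18 (3 equiv), pyridine, DMAP (0.2 equiv), CH2Cl2, 0 °C to rt
Reagents that add atoms: 18 tigloyl chloride [(E)-2-methylbut-2-enoyl chloride], C/C=C(\C)C(Cl)=O
Why: DMAP-catalysed acylation of the only free hydroxyl (C8) with retention at carbon; the (E)-tigloyl geometry is the stable one and is not at risk.

**Compound list**
1 | (E)-3-methylpent-2-en-4-yn-1-ol | OC/C=C(\C)C#C | starting material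
2 | [(2S,3S)-3-ethynyl-3-methyloxiran-2-yl]methanol | OC[C@@H]1O[C@@]1(C)C#C | intermediate
3 | (2S,3R)-2-ethynyl-3-(iodomethyl)-2-methyloxirane | IC[C@@H]1O[C@@]1(C)C#C | intermediate
4 | (R)-3-methylpent-1-en-4-yn-3-ol | C=C[C@@](C)(O)C#C | intermediate
5 | α-methylene-γ-butyrolactone | C=C1CCOC1=O | starting material
6 | (S)-3-methyldihydrofuran-2(3H)-one | C[C@H]1CCOC1=O | intermediate
7 | (3R,7S)-3,9-dihydroxy-3,7-dimethylnon-1-en-4-yn-6-one | OCC[C@H](C)C(=O)C#C[C@](C)(O)C=C | intermediate
8 | (3R,4E,7S)-4-(diethylamino)-3,9-dihydroxy-3,7-dimethylnona-1,4-dien-6-one | OCC[C@H](C)C(=O)/C=C(/N(CC)CC)[C@](C)(O)C=C | intermediate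
9 | (2R)-2-ethenyl-5-[(2S)-4-hydroxybutan-2-yl]-2-methylfuran-3(2H)-one | OCC[C@H](C)C1=CC(=O)[C@@](C)(C=C)O1 | intermediate
10 | 3-{(2R)-5-[(2S)-4-hydroxybutan-2-yl]-2-methyl-3-oxo-2,3-dihydrofuran-2-yl}propanal | OCC[C@H](C)C1=CC(=O)[C@@](C)(CCC=O)O1 | intermediate
11 | ethyl 2-(triphenylphosphoranylidene)propanoate | CCOC(=O)C(C)=P(c1ccccc1)(c1ccccc1)c1ccccc1 | starting material
12 | (2S)-2-(anilinooxy)-3-{(2R)-5-[(2S)-4-hydroxybutan-2-yl]-2-methyl-3-oxo-2,3-dihydrofuran-2-yl}propanal | OCC[C@H](C)C1=CC(=O)[C@@](C)(C[C@H](ONc2ccccc2)C=O)O1 | intermediate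
13 | ethyl (2E,4S)-4-(anilinooxy)-5-{(2R)-5-[(2S)-4-hydroxybutan-2-yl]-2-methyl-3-oxo-2,3-dihydrofuran-2-yl}-2-methylpent-2-enoate | OCC[C@H](C)C1=CC(=O)[C@@](C)(C[C@H](ONc2ccccc2)/C=C(\C)C(=O)OCC)O1 | intermediate
14 | ethyl (2E,4S)-4-hydroxy-5-{(2R)-5-[(2S)-4-hydroxybutan-2-yl]-2-methyl-3-oxo-2,3-dihydrofuran-2-yl}-2-methylpent-2-enoate | OCC[C@H](C)C1=CC(=O)[C@@](C)(C[C@H](O)/C=C(\C)C(=O)OCC)O1 | intermediate
15 | ethyl (2E,4S)-4-hydroxy-2-methyl-5-{(2R)-2-methyl-3-oxo-5-[(2S)-4-oxobutan-2-yl]-2,3-dihydrofuran-2-yl}pent-2-enoate | O=CC[C@H](C)C1=CC(=O)[C@@](C)(C[C@H](O)/C=C(\C)C(=O)OCC)O1 | intermediate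
16 | ethyl (2S)-2-[(4S,6R,7S,8S,10R)-6,8-dihydroxy-1-oxo-3,10-epoxygermacr-2-en-7-yl]propanoate (ring-closed diol ester before lactonisation) | O[C@H]1C[C@@]2(C)OC(=CC2=O)[C@@H](C)C[C@@H](O)[C@@H]1[C@H](C)C(=O)OCC | intermediate
17 | (4S,6R,7R,8S,10R,11S)-8-hydroxy-1-oxo-3,10-epoxygermacr-2-en-6,12-olide | O[C@H]1C[C@@]2(C)OC(=CC2=O)[C@@H](C)C[C@H]2OC(=O)[C@@H](C)[C@H]12 | intermediate
18 | tigloyl chloride, (E)-2-methylbut-2-enoyl chloride | C/C=C(\C)C(Cl)=O | starting material
19 | CNP0235937.1, (4S,6R,7S,8S,10R,11S)-8-tigloyloxy-1-oxo-3,10-epoxygermacr-2-en-6,12-olide | C/C=C(\C)C(=O)O[C@H]1C[C@@]2(C)OC(=CC2=O)[C@@H](C)C[C@H]2OC(=O)[C@@H](C)[C@H]12 | target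

**Count**
Total steps: 11. Longest linear sequence: 10 (steps 1, 2, 4–11); step 3 is the one-step side branch.

**Three steps most likely to fail**

Step 10 (key ring closure). The risks are simple reduction of the aldehyde back to diol 14 (which can be recycled through step 9), pinacol dimerisation, the slow 9-membered closure onto a tiglate-type acceptor, and lactonisation to O8 instead of O6. The fallback sets out from 15 and comes back at 17, and replaces the ketyl by an acyl radical. The aldehyde is oxidised (NaClO2, NaH2PO4, 2-methylbut-2-ene) to the seco-acid F1, which (PhSe)2/PBu3 converts into the Se-phenyl selenoester F2. Slow addition of Bu3SnH/AIBN (benzene, 80 °C, 2 mM) generates the nucleophilic acyl radical, which adds to C7 under the same allylic-strain and tether control and gives the macrocyclic 6-keto ester F3. Hydroxyl-directed syn reduction of the C6 ketone (Et2BOMe, NaBH4, THF/MeOH, −78 °C; the 6,8-syn diol is the one required) and acid-catalysed lactonisation (camphorsulfonic acid) then give 17.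

Step 5 (furanone with a free primary hydroxyl). The primary hydroxyl can compete for C3 (exocyclic enol ether or spiroketal), and C4 is α to a ketone during the sequence. The endocyclic furanone is expected to be the thermodynamic product under the acidic finish, but this is not certain. The fallback sets out from 7 and comes back at 9, and removes the competing nucleophile. The primary hydroxyl is silylated (TBSCl, imidazole) to the silyl ether F4, which is cyclised under neutral conditions with Ph3PAuNTf2 in wet THF (conjugate hydration and cyclodehydration) to the silylated furanone F5. HF·pyridine then returns 9.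

Step 4 (acetylide opening of the lactone). The risks are double addition, enolisation of the lactone (erosion at C4) and low conversion with the dianion. The fallback sets out from 6 and comes back at 7, and changes the acyl donor. Lactone 6 is opened with MeNH(OMe)·HCl/i-PrMgCl to the hydroxy Weinreb amide F6. Three equivalents of the dilithio derivative of 4 (THF, −78 to 0 °C) then add once, through the chelated tetrahedral intermediate, to give 7.

**Further compounds**
F1 | step 10 | (3S)-3-{(2R)-2-[(2S,3E)-5-ethoxy-2-hydroxy-4-methyl-5-oxopent-3-en-1-yl]-2-methyl-3-oxo-2,3-dihydrofuran-5-yl}butanoic acid (seco-acid) | OC(=O)C[C@H](C)C1=CC(=O)[C@@](C)(C[C@H](O)/C=C(\C)C(=O)OCC)O1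
F2 | step 10 | Se-phenyl selenoester of F1 | O=C([Se]c1ccccc1)C[C@H](C)C1=CC(=O)[C@@](C)(C[C@H](O)/C=C(\C)C(=O)OCC)O1
F3 | step 10 | ethyl (2S)-2-[(4S,7R,8S,10R)-8-hydroxy-1,6-dioxo-3,10-epoxygermacr-2-en-7-yl]propanoate (macrocyclic 6-keto ester) | O[C@H]1C[C@@]2(C)OC(=CC2=O)[C@@H](C)CC(=O)[C@@H]1[C@H](C)C(=O)OCC
F4 | step 5 | (3R,7S)-9-[(tert-butyldimethylsilyl)oxy]-3-hydroxy-3,7-dimethylnon-1-en-4-yn-6-one | CC(C)(C)[Si](C)(C)OCC[C@H](C)C(=O)C#C[C@](C)(O)C=C
F5 | step 5 | (2R)-5-{(2S)-4-[(tert-butyldimethylsilyl)oxy]butan-2-yl}-2-ethenyl-2-methylfuran-3(2H)-one | CC(C)(C)[Si](C)(C)OCC[C@H](C)C1=CC(=O)[C@@](C)(C=C)O1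
F6 | step 4 | (2S)-4-hydroxy-N-methoxy-N,2-dimethylbutanamide | OCC[C@H](C)C(=O)N(C)OC
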